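**Remark (assumption).** The SMILES has no stereocentre and no stereogenic double bond, so the target is achiral and the request for a single enantiomer places no demand on the route. The side chain is read as an unbranched nonacosyl (C29) group.

## The problem

The target is 5,7-dihydroxy-2-nonacosyl-4H-chromen-4-one (11): a phloroglucinol-derived benzo-γ-pyranone with an unbranched C29 chain on C2 and hydrogen on C3. With no stereocentre, the difficulty lies in connectivity and handling. First, a 29-carbon chain must be joined to C2 of a polar heterocycle, although no C29 building block is an article of commerce and every chain-bearing intermediate is a poorly soluble wax. Second, the pyranone must close with the right connectivity, because the same components can also give the isomeric 4-alkylcoumarin (carbonyl and chain exchanged) or a five-membered 2-alkylidenebenzofuranone. Third, the two free phenols sit on an electron-rich ring that is easily oxidised and C-substituted, the pyranone opens at C2 under strong aqueous base, and methyl-ether protection would force a harsh demethylation on the last, waxy intermediate. The feature that makes the key step possible is the C4 carbonyl carbon, which lies between ring carbon C4a and the C3(H)=C2(chain) unit, with the ring oxygen O1 ortho to C4a: C4 can come from carbon monoxide, C3–C2 and the chain from a terminal alkyne at the same oxidation level, and ring A from an aryl iodide. Because the three oxygens of ring A (O1, 5-O, 7-O) are related by the threefold symmetry of phloroglucinol, that iodide is the only possible mono-iodide of phloroglucinol, and either of its ortho oxygens closes the same ring.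

## Retrosynthesis

**11 ⇒ 3 + 7 + 8.** Three bonds of the pyranone are cut together: C4a–C4, C4–C3 and O1–C2, along with the three O–acetyl bonds that mask the phenols. The neighbouring cuts are C2–C3 (Claisen logic) and C2–C1' of the chain (alkylation of a 2-methylchromone). Both leave ring closure, chain attachment and deprotection to separate steps. Cutting on both sides of C4 turns the carbonyl carbon into carbon monoxide 8 and the C3(H)=C2(C29H59) unit into terminal alkyne 7. An o-hydroxyaryl ynone is an isomer of the chromone, so no redox adjustment is needed. Ring A becomes aryl iodide 3, whose C–I bond marks C4a. The precursors are a monocyclic C12 iodide, a linear hydrocarbon and a gas, whereas the product holds all 38 carbons, the bicyclic core and both free phenols. The forward reaction must carbonylate before it couples (to ynone triacetate 9), shed the acetates, and close the six-membered ring through amine adduct 10 rather than a five-membered ring.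

**3 ⇒ 2 ⇒ 1.** The C–I bond and the three O–acyl bonds are cut. Phloroglucinol 1 is C3-symmetric, so iodination can give only one mono-iodide, 2, with iodine between two oxygens. This is exactly the relation of C4a to O1 and 5-O in 11. A 3,5-dialkoxyphenol would instead raise an ortho/para question at the iodination and an ether cleavage at the end. Acetylation to 3 gives shelf stability, a less electron-rich ring for oxidative addition, and protecting groups that the amine of the key step removes by itself.

**7 ⇒ 5 ⇒ 4.** The C1≡C2 bond of 7 is traced to the carbonyl carbon of the C30 aldehyde 5 by one-carbon homologation (through diazoalkene 6), and 5 to triacontan-1-ol 4 by oxidation. The cut is placed here and not at C3–C4 of the alkyne (acetylide alkylation), because the C30 alcohol is a readily available long-chain building block whereas a C29 halide is not. C30 plus C1 gives the C31 alkyne whose two sp carbons become C3 and C2 of 11. Both 5 and 7 are unfunctionalised waxes that can be purified by silica filtration and crystallisation, so the forward steps need only tolerate poor solubility.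

## Roads not taken

**Alternative 1:** Baker–Venkataraman route, the most obvious one.
- Cut: C2–C3 and O1–C2.
- Forward key step: base-induced 1,3-acyl shift (intramolecular Claisen) of 2-acetyl-3,5-dimethoxyphenyl triacontanoate A1 to 1-(2-hydroxy-4,6-dimethoxyphenyl)dotriacontane-1,3-dione A2. Acid cyclodehydration then gives 5,7-dimethoxy-2-nonacosyl-4H-chromen-4-one A3, and exhaustive demethylation gives 11.
- Why the chosen plan is better: here the chain enters in the first step, so every operation is run on a wax, and each pyranone bond is made in a separate step. The 7-O-methyl ether has no neighbouring carbonyl to assist cleavage, so forcing Lewis-acid conditions fall on the final compound. The chosen plan makes three ring bonds in one operation, is convergent (longest linear sequence of three), carries the chain through only two hydrocarbon intermediates, and frees the phenols under the ring-forming conditions.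

**Alternative 2:** thermal acylketene condensation with unprotected phloroglucinol (Mentzer type).
- Cut: C4–C4a and O1–C2.
- Forward key step: 5-(1-hydroxytriacontylidene)-2,2-dimethyl-1,3-dioxane-4,6-dione A4 is heated with 1. Loss of acetone and CO2 gives acylketene A5 (3-oxodotriacont-1-en-1-one), which acylates 1, and cyclodehydration would give 11 in two steps without protecting groups.
- Why the chosen plan is better: nothing in the substrates decides which carbonyl of A5 ends up on the ring. O-acylation followed by attack of the ring on the ketone (Pechmann mode), for which phloroglucinol is the most reactive phenol, leads to the isomeric coumarin A6 (5,7-dihydroxy-4-nonacosyl-2H-chromen-2-one). The reaction also needs a melt above 200 °C of a polar triol and a wax that do not mix. In the chosen plan C4 is bound to C4a through an aryl–palladium bond before the chain component enters, so the chromone connectivity is fixed by mechanism. This alternative is shorter, but its outcome rests on a thermal preference.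

**Alternative 3:** anodic mixed Kolbe coupling inside the chain.
- Cut: C8'–C9' of the side chain.
- Forward key step: co-electrolysis of 9-(5,7-dimethoxy-4-oxo-4H-chromen-2-yl)nonanoic acid A7 with excess docosanoic acid A8 (Pt anode, MeOH, partial neutralisation) gives A3, followed by demethylation.
- Why the chosen plan is better: radical–radical coupling is statistical, so both homodimers form. The dimethoxyarene and the enone are exposed to the anode at Kolbe potentials, above their own oxidation potentials. Free phenols are not tolerated, so the ether cleavage of Alternative 1 returns. A7 itself needs a Baker–Venkataraman sequence, so steps are added, not saved. Its only gain, replacing a C30 input by C10 and C22 acids, is not needed because 4 is commercial.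

Key step: step 5

## Route

Step 1
Reactants: 1 phloroglucinol (benzene-1,3,5-triol)
Product: 2 2-iodobenzene-1,3,5-triol
Conditions: I2 (1.0 equiv), NaHCO3 (1.1 equiv), THF/H2O 1:1, 0 °C
Reagents that add atoms: iodine, II
Why: Electrophilic aromatic iodination of a highly electron-rich arene under buffered conditions; the three ring CH positions are equivalent, so only one mono-iodide can form, and one equivalent of iodine at 0 °C should hold the reaction at mono-substitution.

Step 2
Reactants: 2 2-iodobenzene-1,3,5-triol
Product: 3 2-iodobenzene-1,3,5-triyl triacetate
Conditions: Ac2O (4 equiv), pyridine, cat. DMAP, CH2Cl2, 0 °C to rt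
Reagents that add atoms: acetic anhydride, CC(=O)OC(C)=O
Why: Exhaustive O-acetylation of phenols under nucleophilic catalysis; the acetates stabilise the iodide towards air and light, lower the electron density of the ring for oxidative addition, and are removed by the amine in step 5.

Step 3
Reactants: 4 triacontan-1-ol
Product: 5 triacontanal
Conditions: IBX (1.5 equiv), EtOAc, 80 °C; hot filtration
Reagents that add atoms: none
Why: IBX oxidation of a primary alcohol in refluxing ethyl acetate, in which the waxy alcohol dissolves while the oxidant and its reduced form do not; the oxidation stops at the aldehyde.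

Step 4
Reactants: 5 triacontanal
Product: 7 hentriacont-1-yne, via diazoalkene 6 (not isolated)
Conditions: dimethyl (1-diazo-2-oxopropyl)phosphonate (1.3 equiv), K2CO3 (2 equiv), MeOH/THF 1:1, 35 °C
Reagents that add atoms: dimethyl (1-diazo-2-oxopropyl)phosphonate (Ohira–Bestmann reagent), COP(=O)(OC)C(=[N+]=[N-])C(C)=O
Why: Seyferth–Gilbert homologation in the Ohira–Bestmann modification: methanolysis of the reagent releases the diazomethylphosphonate anion, Horner–Wadsworth–Emmons olefination gives 6, and loss of N2 with a 1,2-hydride shift gives the terminal alkyne; the mild carbonate base is tolerated by enolisable aliphatic aldehydes.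

Step 5
Reactants: 3 2-iodobenzene-1,3,5-triyl triacetate; 7 hentriacont-1-yne; 8 carbon monoxide
Product: 11 5,7-dihydroxy-2-nonacosyl-4H-chromen-4-one, via ynone triacetate 9 (not isolated), via diethylaminoenone 10 (not isolated)
Conditions: PdCl2(PPh3)2 (5 mol %), dppp (5 mol %), CO (2 bar), Et2NH/toluene 1:2, sealed vessel, 50 °C then 90 °C; aq. HCl work-up
Reagents that add atoms: none
Why: Pd(0) inserts into the C–I bond of 3, CO insertion gives the aroyl–palladium species, and amine-assisted, copper-free transfer of the acetylide of 7 followed by reductive elimination gives ynone 9, which forms C4a–C4 and C4–C3. Diethylamine then cleaves the three aryl acetates by aminolysis and adds to the ynone to give enaminone 10, whose ortho phenol attacks the amine-bearing carbon and expels diethylamine, which forms O1–C2. The closest known reaction type is the palladium-catalysed carbonylative annulation of o-iodophenols or their acetates with terminal alkynes in secondary amines, which gives flavones and 2-alkylchromones. The pyranone closes in the 6-endo mode (6-endo-trig addition–elimination on 10, equivalent to 6-endo-dig hydroalkoxylation of the ynone); no stereocentre is formed, and the double-bond geometry of 10 is lost on closure. Carbonylative coupling must win over direct Sonogashira coupling, which the absence of copper and the two ortho substituents of the aryl–palladium intermediate (slowing transmetalation more than CO insertion) should secure. Alkynyl transfer to the aroyl–palladium species must also beat capture by the amine, which the hindered 2,6-disubstituted aroyl group and the bulky secondary amine should favour. Six-ring over five-ring (5-exo) closure is secured by the enaminone pathway, in which the amine-bearing carbon is the only electrophilic site and is reached only through the six-membered transition state. Ring A raises no regiochemical question, because the two ortho oxygens of 9 are equivalent by symmetry and the one not used becomes the 5-OH.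

## Compound list

1 | phloroglucinol (benzene-1,3,5-triol) | Oc1cc(O)cc(O)c1 | starting material
2 | 2-iodobenzene-1,3,5-triol | Oc1cc(O)c(I)c(O)c1 | intermediate
3 | 2-iodobenzene-1,3,5-triyl triacetate | CC(=O)Oc1cc(OC(C)=O)c(I)c(OC(C)=O)c1 | intermediate
4 | triacontan-1-ol | CCCCCCCCCCCCCCCCCCCCCCCCCCCCCCO | starting material
5 | triacontanal | CCCCCCCCCCCCCCCCCCCCCCCCCCCCCC=O | intermediate
6 | 1-diazohentriacont-1-ene | CCCCCCCCCCCCCCCCCCCCCCCCCCCCCC=C=[N+]=[N-] | intermediate
7 | hentriacont-1-yne | CCCCCCCCCCCCCCCCCCCCCCCCCCCCCC#C | intermediate
8 | carbon monoxide | [C-]#[O+] | starting material
9 | 2-(dotriacont-2-ynoyl)benzene-1,3,5-triyl triacetate | CCCCCCCCCCCCCCCCCCCCCCCCCCCCCC#CC(=O)c1c(OC(C)=O)cc(OC(C)=O)cc1OC(C)=O | intermediate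
10 | (E)-3-(diethylamino)-1-(2,4,6-trihydroxyphenyl)dotriacont-2-en-1-one | CCN(CC)/C(CCCCCCCCCCCCCCCCCCCCCCCCCCCCC)=C/C(=O)c1c(O)cc(O)cc1O | intermediate
11 | 5,7-dihydroxy-2-nonacosyl-4H-chromen-4-one | CCCCCCCCCCCCCCCCCCCCCCCCCCCCCc1cc(=O)c2c(O)cc(O)cc2o1 | target

## Step count and risk

Total steps: 5. Longest linear sequence: 3 steps (steps 1, 2, 5 or steps 3, 4, 5).

**Step 5 (key step).**
- What may go wrong: premature aminolysis of the acetates before oxidative addition would leave an electron-rich iodophenoxide that loses iodine by protodeiodination. The aroyl–palladium intermediate may be captured by diethylamine (amide formation), or the alkyne may couple directly without CO. After deacetylation, the free phenol may close in the 5-exo mode if amine addition to the ynone is slow. Acetate cleavage or amine elimination may be incomplete.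
- Fallback: it sets out from 7 and returns to the route at 11, replacing the carbonylation by a polar addition and an acid-mediated ring closure. Lithiation of 7 (n-BuLi, THF, 0 °C) and addition to commercial 2,4,6-trimethoxybenzaldehyde should give racemic 1-(2,4,6-trimethoxyphenyl)dotriacont-2-yn-1-ol F1. Oxidation with MnO2 (CH2Cl2, 40 °C) should give 1-(2,4,6-trimethoxyphenyl)dotriacont-2-yn-1-one F2. Excess BBr3 (CH2Cl2, −78 °C to rt) should cleave the two methyl ethers flanking the carbonyl group by chelation, close the pyranone by 6-endo attack of the freed phenol on the Lewis-acid-activated ynone, and then cleave the last ether to give 11. If the last cleavage stalls, 5-hydroxy-7-methoxy-2-nonacosyl-4H-chromen-4-one F3 would be isolated and treated again with BBr3 at 40 °C.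

**Step 1.**
- What may go wrong: over-iodination, because the mono-iodide is still a very electron-rich arene, and oxidative darkening or loss of iodine on storage of the free triol.
- Fallback: it sets out from 1 and returns at 3, bypassing 2 by reversing the order of events. Acetylation of 1 (Ac2O, pyridine) should give benzene-1,3,5-triyl triacetate F4. A single iodination (NIS, cat. TfOH, MeCN, rt) should then give 3, because the triacetate is far less activated than the triol and should stop after one substitution.

**Step 4.**
- What may go wrong: incomplete conversion, because the C30 aldehyde is poorly soluble in a methanol-containing medium, and base-induced aldol self-condensation of the enolisable aldehyde during the slow reaction.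
- Fallback: it sets out from 5 and returns at 7 by a Corey–Fuchs sequence that avoids protic base. CBr4/PPh3 (CH2Cl2, 0 °C, in which 5 dissolves) should give 1,1-dibromohentriacont-1-ene F5. Treatment with n-BuLi (2.2 equiv, THF, −78 °C to rt) and aqueous quench should give 7.

## Further compounds

F1 | step 5 | 1-(2,4,6-trimethoxyphenyl)dotriacont-2-yn-1-ol (racemic) | CCCCCCCCCCCCCCCCCCCCCCCCCCCCCC#CC(O)c1c(OC)cc(OC)cc1OC
F2 | step 5 | 1-(2,4,6-trimethoxyphenyl)dotriacont-2-yn-1-one | CCCCCCCCCCCCCCCCCCCCCCCCCCCCCC#CC(=O)c1c(OC)cc(OC)cc1OC
F3 | step 5 | 5-hydroxy-7-methoxy-2-nonacosyl-4H-chromen-4-one | CCCCCCCCCCCCCCCCCCCCCCCCCCCCCc1cc(=O)c2c(O)cc(OC)cc2o1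
F4 | step 1 | benzene-1,3,5-triyl triacetate | CC(=O)Oc1cc(OC(C)=O)cc(OC(C)=O)c1
F5 | step 4 | 1,1-dibromohentriacont-1-ene | CCCCCCCCCCCCCCCCCCCCCCCCCCCCCC=C(Br)Br
A1 | alternative 1 | 2-acetyl-3,5-dimethoxyphenyl triacontanoate | CCCCCCCCCCCCCCCCCCCCCCCCCCCCCC(=O)Oc1cc(OC)cc(OC)c1C(C)=O
A2 | alternative 1 | 1-(2-hydroxy-4,6-dimethoxyphenyl)dotriacontane-1,3-dione | CCCCCCCCCCCCCCCCCCCCCCCCCCCCCC(=O)CC(=O)c1c(O)cc(OC)cc1OC
A3 | alternative 1 | 5,7-dimethoxy-2-nonacosyl-4H-chromen-4-one | CCCCCCCCCCCCCCCCCCCCCCCCCCCCCc1cc(=O)c2c(OC)cc(OC)cc2o1
A4 | alternative 2 | 5-(1-hydroxytriacontylidene)-2,2-dimethyl-1,3-dioxane-4,6-dione | CCCCCCCCCCCCCCCCCCCCCCCCCCCCCC(O)=C1C(=O)OC(C)(C)OC1=O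
A5 | alternative 2 | 3-oxodotriacont-1-en-1-one (acylketene) | CCCCCCCCCCCCCCCCCCCCCCCCCCCCCC(=O)C=C=O
A6 | alternative 2 | 5,7-dihydroxy-4-nonacosyl-2H-chromen-2-one | CCCCCCCCCCCCCCCCCCCCCCCCCCCCCc1cc(=O)oc2cc(O)cc(O)c12
A7 | alternative 3 | 9-(5,7-dimethoxy-4-oxo-4H-chromen-2-yl)nonanoic acid | OC(=O)CCCCCCCCc1cc(=O)c2c(OC)cc(OC)cc2o1
A8 | alternative 3 | docosanoic acid | CCCCCCCCCCCCCCCCCCCCCC(=O)O
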